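**Retrosynthetic overview**
1. The free phenol is unmasked last by O-benzyl hydrogenolysis; the aryl ketone comes from oxidation of a benzylic aldol carbinol.
2. Key disconnection: the bond between lactone C3 and the aroyl carbon, made by intermolecular aldol addition of the lithium enolate of (R)-4-(3,4-dimethoxybenzyl)oxolan-2-one to O-benzylvanillin. The C4 substituent directs the trans C3/C4 relationship, which is also the thermodynamic arrangement of the β-keto lactone.
3. The lactone is the only ring formed in the route (both arenes are bought). It arises by reductive auxiliary removal and lactonisation of an Evans alkylation product.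
4. C4 (R) is set by alkylating the (S)-4-benzyl-oxazolidinone imide of 3-(3,4-dimethoxyphenyl)propanoic acid with tert-butyl bromoacetate.

Assumption: the target is treated as the keto tautomer drawn, (3S,4R), which is the trans isomer; C3 is an epimerisable β-keto lactone centre and trans is its thermodynamic configuration.

**Route**

Step 1
Reactants: 1 3-(3,4-dimethoxyphenyl)propanoic acid; 2 pivaloyl chloride; 3 (S)-4-benzyl-1,3-oxazolidin-2-one
Product: 5 (4S)-4-benzyl-3-[3-(3,4-dimethoxyphenyl)propanoyl]-1,3-oxazolidin-2-one, via mixed pivalic anhydride 4 (not isolated)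
Conditions: PivCl, Et3N, THF, −20 °C, 1 h; then LiCl, 3, −20 °C → rt, 4 h
Reagents that add atoms: (S)-4-benzyl-1,3-oxazolidin-2-one (3), O=C1OC[C@H](Cc2ccccc2)N1
Why: Mixed-anhydride N-acylation, in which the LiCl-activated oxazolidinone attacks the less hindered carbonyl of the pivalic anhydride; no stereocentre is formed and the auxiliary centre is untouched.

Step 2
Reactants: 5 (4S)-4-benzyl-3-[3-(3,4-dimethoxyphenyl)propanoyl]-1,3-oxazolidin-2-one; 6 tert-butyl bromoacetate
Product: 8 tert-butyl (3R)-4-[(4S)-4-benzyl-2-oxo-1,3-oxazolidin-3-yl]-3-(3,4-dimethoxybenzyl)-4-oxobutanoate, via sodium Z-enolate 7 (not isolated)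
Conditions: NaN(SiMe3)2 (1.1 equiv), THF, −78 °C, 1 h; then BrCH2CO2tBu (2 equiv), −78 → −40 °C, 3 h
Reagents that add atoms: tert-butyl bromoacetate (6), CC(C)(C)OC(=O)CBr
Why: Evans asymmetric alkylation, in which the chelated sodium Z-enolate is alkylated on the face opposite the auxiliary benzyl group, setting the new centre as R (minor diastereomer removed by chromatography or crystallisation).

Step 3
Reactants: 8 tert-butyl (3R)-4-[(4S)-4-benzyl-2-oxo-1,3-oxazolidin-3-yl]-3-(3,4-dimethoxybenzyl)-4-oxobutanoate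
Product: 10 (4R)-4-(3,4-dimethoxybenzyl)oxolan-2-one, via tert-butyl hydroxy ester 9 (not isolated)
Conditions: LiBH4 (1.5 equiv), MeOH (1.5 equiv), THF, 0 °C, 2 h; aqueous work-up; then TsOH·H2O (10 mol %), toluene, 80 °C, 2 h
Reagents that add atoms: none
Why: Chemoselective reductive cleavage of the imide carbonyl by LiBH4 (the tert-butyl ester is spared), then acid-catalysed intramolecular transesterification (lactonisation); the stereocentre is not touched and becomes the non-epimerisable C4.

Step 4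
Reactants: 10 (4R)-4-(3,4-dimethoxybenzyl)oxolan-2-one; 11 4-(benzyloxy)-3-methoxybenzaldehyde
Product: 13 (3S,4R)-3-[(4-benzyloxy-3-methoxyphenyl)(hydroxy)methyl]-4-(3,4-dimethoxybenzyl)oxolan-2-one (both carbinol epimers), via lithium lactone enolate 12 (not isolated)
Conditions: LiN(iPr)2 (1.1 equiv), THF, −78 °C, 45 min; then 11 (1.1 equiv), −78 °C, 1 h; AcOH quench at −78 °C
Reagents that add atoms: 4-(benzyloxy)-3-methoxybenzaldehyde (11), COc1cc(C=O)ccc1OCc1ccccc1
Why: Intermolecular aldol addition of a lactone lithium enolate to a non-enolisable aryl aldehyde; the aldehyde approaches anti to the C4 benzyl group, setting C3 trans (3S), and the carbinol centre forms as a mixture that is erased in step 5.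

Step 5
Reactants: 13 (3S,4R)-3-[(4-benzyloxy-3-methoxyphenyl)(hydroxy)methyl]-4-(3,4-dimethoxybenzyl)oxolan-2-one
Product: 14 (3S,4R)-3-(4-benzyloxy-3-methoxybenzoyl)-4-(3,4-dimethoxybenzyl)oxolan-2-one
Conditions: Dess–Martin periodinane (1.3 equiv), CH2Cl2, 0 °C → rt, 1 h; aq Na2S2O3/NaHCO3 work-up
Reagents that add atoms: none
Why: Dess–Martin oxidation of a benzylic secondary alcohol under near-neutral conditions avoids retro-aldol cleavage; both carbinol epimers converge on one ketone and the acidic C3–H lets the β-keto lactone settle in the favoured trans (3S,4R) form.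

Step 6
Reactants: 14 (3S,4R)-3-(4-benzyloxy-3-methoxybenzoyl)-4-(3,4-dimethoxybenzyl)oxolan-2-one
Product: 15 (3S,4R)-4-(3,4-dimethoxybenzyl)-3-(4-hydroxy-3-methoxybenzoyl)oxolan-2-one
Conditions: H2 (1 atm), 10% Pd/C (palladium on carbon), EtOAc, rt, 1–2 h, stopped when 14 is consumed
Reagents that add atoms: none
Why: Catalytic hydrogenolysis of the benzyl aryl ether is much faster than reduction of the electron-rich aryl ketone, and the neutral conditions leave the lactone, the methyl ethers and the trans C3/C4 configuration intact.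

**Compound list**
1 | 3-(3,4-dimethoxyphenyl)propanoic acid | COc1ccc(CCC(=O)O)cc1OC | starting material
2 | pivaloyl chloride | CC(C)(C)C(=O)Cl | starting material
3 | (S)-4-benzyl-1,3-oxazolidin-2-one | O=C1OC[C@H](Cc2ccccc2)N1 | starting material
4 | 3-(3,4-dimethoxyphenyl)propanoic pivalic anhydride | COc1ccc(CCC(=O)OC(=O)C(C)(C)C)cc1OC | intermediate
5 | (4S)-4-benzyl-3-[3-(3,4-dimethoxyphenyl)propanoyl]-1,3-oxazolidin-2-one | COc1ccc(CCC(=O)N2[C@@H](Cc3ccccc3)COC2=O)cc1OC | intermediate
6 | tert-butyl bromoacetate | CC(C)(C)OC(=O)CBr | starting material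
7 | sodium (Z)-enolate of 5 | COc1ccc(C/C=C(\[O-])N2[C@@H](Cc3ccccc3)COC2=O)cc1OC.[Na+] | intermediate
8 | tert-butyl (3R)-4-[(4S)-4-benzyl-2-oxo-1,3-oxazolidin-3-yl]-3-(3,4-dimethoxybenzyl)-4-oxobutanoate | CC(C)(C)OC(=O)C[C@@H](Cc1ccc(OC)c(OC)c1)C(=O)N1[C@@H](Cc2ccccc2)COC1=O | intermediate
9 | tert-butyl (3R)-3-(3,4-dimethoxybenzyl)-4-hydroxybutanoate | CC(C)(C)OC(=O)C[C@@H](Cc1ccc(OC)c(OC)c1)CO | intermediate
10 | (4R)-4-(3,4-dimethoxybenzyl)oxolan-2-one | O=C1C[C@@H](Cc2ccc(OC)c(OC)c2)CO1 | intermediate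
11 | 4-(benzyloxy)-3-methoxybenzaldehyde (O-benzylvanillin) | COc1cc(C=O)ccc1OCc1ccccc1 | starting material
12 | lithium enolate of 10 | [Li+].[O-]C1=C[C@@H](Cc2ccc(OC)c(OC)c2)CO1 | intermediate
13 | (3S,4R)-3-[(4-benzyloxy-3-methoxyphenyl)(hydroxy)methyl]-4-(3,4-dimethoxybenzyl)oxolan-2-one, carbinol centre unassigned (both epimers) | COc1cc(C(O)[C@H]2C(=O)OC[C@@H]2Cc2ccc(OC)c(OC)c2)ccc1OCc1ccccc1 | intermediate
14 | (3S,4R)-3-(4-benzyloxy-3-methoxybenzoyl)-4-(3,4-dimethoxybenzyl)oxolan-2-one | COc1cc(C(=O)[C@H]2C(=O)OC[C@@H]2Cc2ccc(OC)c(OC)c2)ccc1OCc1ccccc1 | intermediate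
15 | (3S,4R)-4-(3,4-dimethoxybenzyl)-3-(4-hydroxy-3-methoxybenzoyl)oxolan-2-one | COc1cc(C(=O)[C@H]2C(=O)OC[C@@H]2Cc2ccc(OC)c(OC)c2)ccc1O | target

**Summary**
Total step count: 6. Longest linear sequence: 6 steps (1 → 15).

**Steps most likely to fail, with fallbacks**

Step 3 (LiBH4 may attack the tert-butyl ester or open the oxazolidinone ring). The fallback sets out from 8 and comes back at 9. Compound 8 is cleaved hydrolytically with LiOH/H2O2 (THF–H2O, 0 °C, Na2SO3 quench), giving (2R)-4-tert-butoxy-2-(3,4-dimethoxybenzyl)-4-oxobutanoic acid F1 and returning the auxiliary. The free acid is then reduced chemoselectively with BH3·SMe2 (THF, 0 °C → rt) to hydroxy ester 9, which is lactonised with TsOH as in step 3.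

Step 5 (retro-aldol cleavage of 13 or over-oxidation at the doubly activated C3). The fallback sets out from 10 and comes back at 14, bypassing the carbinol with a crossed Claisen acylation. Aldehyde 11 is oxidised (NaClO2, NaH2PO4, 2-methyl-2-butene, t-BuOH–H2O) to 4-(benzyloxy)-3-methoxybenzoic acid F2. This is activated with 1,1'-carbonyldiimidazole (THF, rt) to [4-(benzyloxy)-3-methoxyphenyl](1H-imidazol-1-yl)methanone F3. Lactone 10 is converted into enolate 12 with LiN(SiMe3)2 (2.2 equiv, THF, −78 °C) and F3 is added; the second equivalent of base holds the product as its enolate, and acidic work-up gives 14 directly, trans by equilibration.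

Step 6 (hydrogenolysis may also reduce the aryl ketone). The fallback sets out from 10 and comes back at 15, carrying a fluoride-labile silyl ether through the same sequence. Commercial vanillin is silylated (TBSCl, imidazole, DMF, rt) to 4-[(tert-butyldimethylsilyl)oxy]-3-methoxybenzaldehyde F4. Aldol addition of enolate 12 (from 10, LiN(iPr)2, THF, −78 °C) to F4 gives (3S,4R)-3-[{4-[(tert-butyldimethylsilyl)oxy]-3-methoxyphenyl}(hydroxy)methyl]-4-(3,4-dimethoxybenzyl)oxolan-2-one F5. Dess–Martin oxidation gives (3S,4R)-3-{4-[(tert-butyldimethylsilyl)oxy]-3-methoxybenzoyl}-4-(3,4-dimethoxybenzyl)oxolan-2-one F6. Bu4NF buffered with AcOH (THF, 0 °C) then removes the silyl group to give 15 without any reducing agent.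

**Further compounds**
F1 | step 3 | (2R)-4-tert-butoxy-2-(3,4-dimethoxybenzyl)-4-oxobutanoic acid | CC(C)(C)OC(=O)C[C@@H](Cc1ccc(OC)c(OC)c1)C(=O)O
F2 | step 5 | 4-(benzyloxy)-3-methoxybenzoic acid | COc1cc(C(=O)O)ccc1OCc1ccccc1
F3 | step 5 | [4-(benzyloxy)-3-methoxyphenyl](1H-imidazol-1-yl)methanone | COc1cc(C(=O)n2ccnc2)ccc1OCc1ccccc1
F4 | step 6 | 4-[(tert-butyldimethylsilyl)oxy]-3-methoxybenzaldehyde | COc1cc(C=O)ccc1O[Si](C)(C)C(C)(C)C
F5 | step 6 | (3S,4R)-3-[{4-[(tert-butyldimethylsilyl)oxy]-3-methoxyphenyl}(hydroxy)methyl]-4-(3,4-dimethoxybenzyl)oxolan-2-one (both carbinol epimers) | COc1cc(C(O)[C@H]2C(=O)OC[C@@H]2Cc2ccc(OC)c(OC)c2)ccc1O[Si](C)(C)C(C)(C)C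
F6 | step 6 | (3S,4R)-3-{4-[(tert-butyldimethylsilyl)oxy]-3-methoxybenzoyl}-4-(3,4-dimethoxybenzyl)oxolan-2-one | COc1cc(C(=O)[C@H]2C(=O)OC[C@@H]2Cc2ccc(OC)c(OC)c2)ccc1O[Si](C)(C)C(C)(C)C
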